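**Plan**

- Retrosynthesis: the C1'–O acyl bond and the two ring A MOM ethers go first, the quinone carbonyls C1 and C4 are taken back to carbinols, and ring B is then cut at C2=C3 by ring-closing metathesis. Further cuts are C4–C4a (aryllithium + acrolein), C1–C2 (2-lithioalkene + aryl aldehyde) and C1–C8a (formylation).
- Enabling feature: ring B holds a single C=C, C2=C3 (side chain on C2, H on C3), and its other two carbons, C1 and C4, are carbonyl carbons bonded to ring A. Its reduced form is therefore the cyclohexene that two ortho allylic carbinol arms on a benzene close by metathesis.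
- Forward: a six-step side-chain fragment (2-bromoalkene 11) and a two-step ring A aldehyde (15) are joined at C1–C2, and the vinyl carbinol arm is attached at C4a. Ring B is then closed (ring A is bought as the benzene ring of bromohydroquinone), and oxidation, silyl-to-acyl exchange at C1' and MOM removal finish the naphthazarin.
- Stereochemistry: the only stereocentre, C1' (R), is set by asymmetric transfer hydrogenation of an alkynyl ketone in step 3 and is not touched again. The C1 and C4 carbinols are passed on as epimer mixtures and erased in step 12.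

Key step: step 11

Assumption: the carbinol centres at C1 and C4 made in steps 9 and 10 are carried as epimer mixtures because step 12 turns both into carbonyl carbons, and the naphthazarin is written in the tautomer given for the target.

**Route**

Step 1
Reactants: 1 4-methylpent-3-enoic acid
Product: 3 N-methoxy-N,4-dimethylpent-3-enamide, via acyl imidazole 2 (not isolated)
Conditions: CDI, CH2Cl2, 0 °C → rt; then MeNH(OMe)·HCl, rt
Reagents that add atoms: N,O-dimethylhydroxylamine hydrochloride, CNOC.Cl; 1,1'-carbonyldiimidazole, O=C(n1ccnc1)n1ccnc1 (its imidazole stays only in 2)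
Why: Acyl imidazole formation followed by aminolysis is a standard Weinreb amide synthesis that needs no strong base, so the β,γ-alkene should stay out of conjugation.

Step 2
Reactants: 3 N-methoxy-N,4-dimethylpent-3-enamide; 4 ethynyltrimethylsilane
Product: 6 6-methyl-1-(trimethylsilyl)hept-5-en-1-yn-3-one, via lithium acetylide 5 (not isolated)
Conditions: 4, n-BuLi, THF, −78 °C; then 3, −78 → 0 °C; aq NH4Cl
Reagents that add atoms: n-butyllithium, [Li]CCCC (lithium, in 5 only)
Why: In this Weinreb ketone synthesis the acetylide adds once and the chelated tetrahedral adduct persists until the cold, weakly acidic quench, which should also keep the β,γ-unsaturated ynone from isomerising.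

Step 3
Reactants: 6 6-methyl-1-(trimethylsilyl)hept-5-en-1-yn-3-one
Product: 7 (3R)-6-methyl-1-(trimethylsilyl)hept-5-en-1-yn-3-ol
Conditions: Ru(p-cymene)[(R,R)-TsNCHPhCHPhNH] (1 mol %), i-PrOH, rt
Reagents that add atoms: none
Why: In the Noyori asymmetric transfer hydrogenation of an alkynyl ketone the Ru–H/N–H pair delivers hydride and proton through a six-membered transition state with the alkynyl group in the site normally taken by an aryl group, so the (R,R)-ligand should give the (R)-carbinol that becomes C1', and the base-free amido catalyst avoids enolisation of the allylic α-CH2.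

Step 4
Reactants: 7 (3R)-6-methyl-1-(trimethylsilyl)hept-5-en-1-yn-3-ol
Product: 8 (3R)-3-(tert-butyldimethylsilyloxy)-6-methyl-1-(trimethylsilyl)hept-5-en-1-yne
Conditions: TBSCl, imidazole, DMF, rt
Reagents that add atoms: tert-butyldimethylsilyl chloride, CC(C)(C)[Si](C)(C)Cl
Why: Imidazole-promoted silylation of a secondary alcohol is routine, and the TBS ether should tolerate the organolithium, metathesis and oxidation steps ahead before fluoride removes it.

Step 5
Reactants: 8 (3R)-3-(tert-butyldimethylsilyloxy)-6-methyl-1-(trimethylsilyl)hept-5-en-1-yne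
Product: 9 (3R)-3-(tert-butyldimethylsilyloxy)-6-methylhept-5-en-1-yne
Conditions: K2CO3 (cat.), MeOH, rt
Reagents that add atoms: none
Why: Methoxide-mediated protiodesilylation cleaves the alkynyl C–Si bond selectively, whereas a secondary TBS ether is stable to K2CO3 in methanol.

Step 6
Reactants: 9 (3R)-3-(tert-butyldimethylsilyloxy)-6-methylhept-5-en-1-yne
Product: 11 (3R)-2-bromo-3-(tert-butyldimethylsilyloxy)-6-methylhepta-1,5-diene, via alkenylborane 10 (not isolated)
Conditions: B-bromo-9-BBN, CH2Cl2, 0 °C; then AcOH, 0 °C → rt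
Reagents that add atoms: B-bromo-9-borabicyclo[3.3.1]nonane, BrB1C2CCCC1CCC2
Why: In this bromoboration–protodeboronation the B–Br reagent adds cis across the terminal alkyne with bromine on the internal carbon and leaves the trisubstituted alkene alone, and acetic acid then protonates the alkenyl C–B bond to give the 2-bromo-1-alkene.

Step 7
Reactants: 12 2-bromobenzene-1,4-diol
Product: 13 2-bromo-1,4-bis(methoxymethoxy)benzene
Conditions: MOMCl, i-Pr2NEt, CH2Cl2, 0 °C → rt
Reagents that add atoms: chloromethyl methyl ether, COCCl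
Why: O-Alkylation of both phenols gives MOM ethers that withstand the lithium reagents, stabilise neighbouring aryllithiums by chelation and can be removed at the end with mild acid, which methyl ethers on a naphthazarin cannot.

Step 8
Reactants: 13 2-bromo-1,4-bis(methoxymethoxy)benzene
Product: 15 2-bromo-3,6-bis(methoxymethoxy)benzaldehyde, via aryllithium 14 (not isolated)
Conditions: LiN(i-Pr)2, THF, −78 °C; then DMF, −78 → 0 °C; H2O
Reagents that add atoms: N,N-dimethylformamide, CN(C)C=O; lithium diisopropylamide, [Li]N(C(C)C)C(C)C (lithium, in 14 only)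
Why: In this directed ortho-metalation the amide base removes the most acidic ring proton, the one flanked by bromine and an OMOM group, and at −78 °C the ortho-bromoaryllithium should be formylated by DMF before it can lose LiBr.

Step 9
Reactants: 11 (3R)-2-bromo-3-(tert-butyldimethylsilyloxy)-6-methylhepta-1,5-diene; 15 2-bromo-3,6-bis(methoxymethoxy)benzaldehyde
Product: 17 (3R)-1-[2-bromo-3,6-bis(methoxymethoxy)phenyl]-3-(tert-butyldimethylsilyloxy)-6-methyl-2-methylidenehept-5-en-1-ol (both C1 epimers), via 2-lithioalkene 16 (not isolated)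
Conditions: 11, t-BuLi (2 equiv), Et2O, −78 °C; then 15, THF, −78 °C; H2O
Reagents that add atoms: tert-butyllithium, [Li]C(C)(C)C (lithium, in 16 only)
Why: Bromine–lithium exchange on the vinyl bromide gives a configurationally untouched 2-lithioalkene that should add 1,2 to the aldehyde much faster than it exchanges with the aryl bromide, and the new carbinol centre forms without control because it is oxidised later.

Step 10
Reactants: 17 (3R)-1-[2-bromo-3,6-bis(methoxymethoxy)phenyl]-3-(tert-butyldimethylsilyloxy)-6-methyl-2-methylidenehept-5-en-1-ol; 18 prop-2-enal (acrolein)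
Product: 20 (3R)-3-(tert-butyldimethylsilyloxy)-1-[2-(1-hydroxyprop-2-en-1-yl)-3,6-bis(methoxymethoxy)phenyl]-6-methyl-2-methylidenehept-5-en-1-ol (carbinol epimers), via dilithio alkoxide 19 (not isolated)
Conditions: n-BuLi (2.1 equiv), THF, −78 °C; then 18, −78 °C; H2O
Reagents that add atoms: n-butyllithium, [Li]CCCC (lithium, in 19 only)
Why: The first equivalent of n-BuLi forms the alkoxide and the second effects bromine–lithium exchange to an OMOM-chelated aryllithium, which should add 1,2 to acrolein as a hard organolithium and again give an inconsequential epimer mixture.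

Step 11
Reactants: 20 (3R)-3-(tert-butyldimethylsilyloxy)-1-[2-(1-hydroxyprop-2-en-1-yl)-3,6-bis(methoxymethoxy)phenyl]-6-methyl-2-methylidenehept-5-en-1-ol
Product: 21 2-[(1R)-1-(tert-butyldimethylsilyloxy)-4-methylpent-3-en-1-yl]-5,8-bis(methoxymethoxy)-1,4-dihydronaphthalene-1,4-diol (carbinol epimers)
Conditions: second-generation Grubbs catalyst RuCl2(=CHPh)(PCy3)(H2IMes) (5 mol %), CH2Cl2 (5 mM), 40 °C
Reagents that add atoms: none
Why: Initiation should occur at the monosubstituted vinyl group on the C4 carbinol, the least hindered alkene; the ruthenium alkylidene formed there engages the nearby 1,1-disubstituted alkene in a [2+2] cycloaddition, and the metallacyclobutane opens productively to give C2=C3 while the two methylidene units leave as ethylene. The closest known reaction type is ring-closing metathesis of ortho-bis(1-hydroxyallyl)arenes to 1,4-dihydronaphthalene-1,4-diols. Ring B closes as a six-membered carbocycle with the new double bond inside the ring, the ortho arrangement on ring A holding both alkenes within reach and ethylene loss driving the reaction forward. No stereocentre is created: the C1 and C4 carbinols remain epimer mixtures, all of which can cyclise, and C1' lies outside the reacting atoms. The step needs chemoselectivity among three alkenes, which the substrate secures because the trisubstituted prenyl alkene engages slowly and could only close a nine-membered ring with the vinyl arm or a four-membered ring with the methylidene arm, while high dilution suppresses intermolecular metathesis.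

Step 12
Reactants: 21 2-[(1R)-1-(tert-butyldimethylsilyloxy)-4-methylpent-3-en-1-yl]-5,8-bis(methoxymethoxy)-1,4-dihydronaphthalene-1,4-diol
Product: 22 2-[(1R)-1-(tert-butyldimethylsilyloxy)-4-methylpent-3-en-1-yl]-5,8-bis(methoxymethoxy)naphthalene-1,4-dione
Conditions: IBX (2.5 equiv), DMSO, rt
Reagents that add atoms: none
Why: Oxidation of either allylic, benzylic carbinol with IBX gives a 4-hydroxynaphthalen-1(4H)-one that is oxidised again or tautomerises to the naphthalene-1,4-diol and is then oxidised, so both pathways converge on the 1,4-quinone under near-neutral conditions that spare the MOM and TBS ethers.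

Step 13
Reactants: 22 2-[(1R)-1-(tert-butyldimethylsilyloxy)-4-methylpent-3-en-1-yl]-5,8-bis(methoxymethoxy)naphthalene-1,4-dione
Product: 23 2-[(1R)-1-hydroxy-4-methylpent-3-en-1-yl]-5,8-bis(methoxymethoxy)naphthalene-1,4-dione
Conditions: HF·pyridine, pyridine, THF, 0 °C → rt
Reagents that add atoms: none
Why: Fluoride-driven Si–O cleavage under buffered, weakly acidic conditions should remove the TBS group without the base that could enolise the quinone through the C1'–H and without touching the aryl MOM ethers.

Step 14
Reactants: 23 2-[(1R)-1-hydroxy-4-methylpent-3-en-1-yl]-5,8-bis(methoxymethoxy)naphthalene-1,4-dione; 24 3-methylbut-2-enoic acid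
Product: 25 (1R)-1-[5,8-bis(methoxymethoxy)-1,4-dioxo-1,4-dihydronaphthalen-2-yl]-4-methylpent-3-en-1-yl 3-methylbut-2-enoate
Conditions: DCC, DMAP (cat.), CH2Cl2, 0 °C → rt
Reagents that add atoms: none
Why: Steglich esterification acylates the secondary alcohol through the O-acylisourea and acylpyridinium without breaking the C1'–O bond, so the configuration is kept, and carbodiimide activation avoids the ketene pathway by which the acid chloride would deconjugate.

Step 15
Reactants: 25 (1R)-1-[5,8-bis(methoxymethoxy)-1,4-dioxo-1,4-dihydronaphthalen-2-yl]-4-methylpent-3-en-1-yl 3-methylbut-2-enoate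
Product: 26 (1R)-1-(5,8-dihydroxy-1,4-dioxo-1,4-dihydronaphthalen-2-yl)-4-methylpent-3-en-1-yl 3-methylbut-2-enoate (target)
Conditions: 3 M aq HCl, THF, rt
Reagents that add atoms: none
Why: Acid-catalysed hydrolysis of the two aryl MOM acetals, assisted by the peri carbonyl groups, should release the hydrogen-bonded naphthazarin, and because the C1' oxygen is acylated it cannot add to the prenyl alkene under the acid.

**Compound list**

1 | 4-methylpent-3-enoic acid | CC(C)=CCC(O)=O | starting material
2 | 1-(4-methylpent-3-enoyl)-1H-imidazole (acyl imidazole) | CC(C)=CCC(=O)n1ccnc1 | intermediate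
3 | N-methoxy-N,4-dimethylpent-3-enamide | CC(C)=CCC(=O)N(C)OC | intermediate
4 | ethynyltrimethylsilane | C#C[Si](C)(C)C | starting material
5 | [2-(trimethylsilyl)ethynyl]lithium (lithium acetylide) | [Li]C#C[Si](C)(C)C | intermediate
6 | 6-methyl-1-(trimethylsilyl)hept-5-en-1-yn-3-one | CC(C)=CCC(=O)C#C[Si](C)(C)C | intermediate
7 | (3R)-6-methyl-1-(trimethylsilyl)hept-5-en-1-yn-3-ol | CC(C)=CC[C@@H](O)C#C[Si](C)(C)C | intermediate
8 | (3R)-3-(tert-butyldimethylsilyloxy)-6-methyl-1-(trimethylsilyl)hept-5-en-1-yne | CC(C)=CC[C@@H](O[Si](C)(C)C(C)(C)C)C#C[Si](C)(C)C | intermediate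
9 | (3R)-3-(tert-butyldimethylsilyloxy)-6-methylhept-5-en-1-yne | CC(C)=CC[C@@H](O[Si](C)(C)C(C)(C)C)C#C | intermediate
10 | 9-[(1Z,3R)-2-bromo-3-(tert-butyldimethylsilyloxy)-6-methylhepta-1,5-dien-1-yl]-9-borabicyclo[3.3.1]nonane (alkenylborane) | CC(C)=CC[C@@H](O[Si](C)(C)C(C)(C)C)/C(Br)=C/B1C2CCCC1CCC2 | intermediate
11 | (3R)-2-bromo-3-(tert-butyldimethylsilyloxy)-6-methylhepta-1,5-diene | CC(C)=CC[C@@H](O[Si](C)(C)C(C)(C)C)C(Br)=C | intermediate
12 | 2-bromobenzene-1,4-diol (bromohydroquinone) | Oc1ccc(O)c(Br)c1 | starting material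
13 | 2-bromo-1,4-bis(methoxymethoxy)benzene | COCOc1ccc(OCOC)c(Br)c1 | intermediate
14 | [2-bromo-3,6-bis(methoxymethoxy)phenyl]lithium (aryllithium) | COCOc1ccc(OCOC)c([Li])c1Br | intermediate
15 | 2-bromo-3,6-bis(methoxymethoxy)benzaldehyde | COCOc1ccc(OCOC)c(C=O)c1Br | intermediate
16 | [(3R)-3-(tert-butyldimethylsilyloxy)-6-methylhepta-1,5-dien-2-yl]lithium (2-lithioalkene) | CC(C)=CC[C@@H](O[Si](C)(C)C(C)(C)C)C([Li])=C | intermediate
17 | (3R)-1-[2-bromo-3,6-bis(methoxymethoxy)phenyl]-3-(tert-butyldimethylsilyloxy)-6-methyl-2-methylidenehept-5-en-1-ol, both C1 epimers | CC(C)=CC[C@@H](O[Si](C)(C)C(C)(C)C)C(=C)C(O)c1c(OCOC)ccc(OCOC)c1Br | intermediate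
18 | prop-2-enal (acrolein) | C=CC=O | starting material
19 | lithium (3R)-3-(tert-butyldimethylsilyloxy)-1-[2-lithio-3,6-bis(methoxymethoxy)phenyl]-6-methyl-2-methylidenehept-5-en-1-olate (dilithio alkoxide) | CC(C)=CC[C@@H](O[Si](C)(C)C(C)(C)C)C(=C)C(O[Li])c1c(OCOC)ccc(OCOC)c1[Li] | intermediate
20 | (3R)-3-(tert-butyldimethylsilyloxy)-1-[2-(1-hydroxyprop-2-en-1-yl)-3,6-bis(methoxymethoxy)phenyl]-6-methyl-2-methylidenehept-5-en-1-ol, carbinol epimers | CC(C)=CC[C@@H](O[Si](C)(C)C(C)(C)C)C(=C)C(O)c1c(OCOC)ccc(OCOC)c1C(O)C=C | intermediate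
21 | 2-[(1R)-1-(tert-butyldimethylsilyloxy)-4-methylpent-3-en-1-yl]-5,8-bis(methoxymethoxy)-1,4-dihydronaphthalene-1,4-diol, carbinol epimers | CC(C)=CC[C@@H](O[Si](C)(C)C(C)(C)C)C1=CC(O)c2c(OCOC)ccc(OCOC)c2C1O | intermediate
22 | 2-[(1R)-1-(tert-butyldimethylsilyloxy)-4-methylpent-3-en-1-yl]-5,8-bis(methoxymethoxy)naphthalene-1,4-dione | CC(C)=CC[C@@H](O[Si](C)(C)C(C)(C)C)C1=CC(=O)c2c(OCOC)ccc(OCOC)c2C1=O | intermediate
23 | 2-[(1R)-1-hydroxy-4-methylpent-3-en-1-yl]-5,8-bis(methoxymethoxy)naphthalene-1,4-dione | CC(C)=CC[C@@H](O)C1=CC(=O)c2c(OCOC)ccc(OCOC)c2C1=O | intermediate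
24 | 3-methylbut-2-enoic acid | CC(C)=CC(O)=O | starting material
25 | (1R)-1-[5,8-bis(methoxymethoxy)-1,4-dioxo-1,4-dihydronaphthalen-2-yl]-4-methylpent-3-en-1-yl 3-methylbut-2-enoate | CC(C)=CC[C@@H](OC(=O)C=C(C)C)C1=CC(=O)c2c(OCOC)ccc(OCOC)c2C1=O | intermediate
26 | (1R)-1-(5,8-dihydroxy-1,4-dioxo-1,4-dihydronaphthalen-2-yl)-4-methylpent-3-en-1-yl 3-methylbut-2-enoate | CC(C)=CC[C@@H](OC(=O)C=C(C)C)C1=CC(=O)c2c(O)ccc(O)c2C1=O | target

**Step count**

Total: 15 steps. Longest linear sequence: 13 steps (steps 1–6 and 9–15, from 4-methylpent-3-enoic acid); the ring A branch (steps 7–8) joins at step 9.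

**Steps most likely to fail**

Step 11 (ring closure). The crowded 1,1-disubstituted alkene, flanked by two branched carbinol carbons, may engage slowly. That would give ruthenium hydride species time to isomerise the free allylic carbinols to ketones, and the product diol may lose water and aromatise. Fallback: starting from 20, both carbinols are silylated (TMSCl, imidazole, CH2Cl2, 0 °C) to the bis(trimethylsilyl) ether of 20 F1. This is closed with the same second-generation Grubbs catalyst in toluene at 60–80 °C to 2-[(1R)-1-(tert-butyldimethylsilyloxy)-4-methylpent-3-en-1-yl]-5,8-bis(methoxymethoxy)-1,4-bis(trimethylsilyloxy)-1,4-dihydronaphthalene F2. K2CO3 in MeOH should then cleave only the two trimethylsilyl ethers, and the route is rejoined at 21.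

Step 10 (second arm). Acrolein may polymerise under the anionic conditions, or the hindered aryllithium may be protonated instead of adding, returning debrominated material. Fallback: starting from 17, the same dilithio alkoxide 19 is quenched with DMF. Aqueous work-up should give the ring-closed hydroxy aldehyde, the lactol 3-[(3R)-3-(tert-butyldimethylsilyloxy)-6-methylhepta-1,5-dien-2-yl]-4,7-bis(methoxymethoxy)-1,3-dihydro-2-benzofuran-1-ol F3. An excess of cheap CH2=CHMgBr in THF at 0 °C opens the lactol and adds to the aldehyde, and the route is rejoined at 20.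

Step 6 (vinyl bromide). The Lewis-acidic boron bromide may ionise or cleave the propargylic silyl ether, or add with incomplete regiocontrol. Fallback: starting from 9, hydrostannation with Bu3SnH and catalytic Mo(CO)3(CNt-Bu)3 in THF at 55 °C should place tin on the internal carbon of a propargylic ether and give tributyl[(3R)-3-(tert-butyldimethylsilyloxy)-6-methylhepta-1,5-dien-2-yl]stannane F4. Iododestannylation with I2 in CH2Cl2 at 0 °C gives (3R)-3-(tert-butyldimethylsilyloxy)-2-iodo-6-methylhepta-1,5-diene F5. Iodine–lithium exchange with t-BuLi in Et2O at −78 °C then delivers the 2-lithioalkene, and the route is rejoined at 16.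

**Further compounds**

F1 | step 11 | (3R)-3-(tert-butyldimethylsilyloxy)-1-{3,6-bis(methoxymethoxy)-2-[1-(trimethylsilyloxy)prop-2-en-1-yl]phenyl}-6-methyl-2-methylidene-1-(trimethylsilyloxy)hept-5-ene (bis(trimethylsilyl) ether of 20) | CC(C)=CC[C@@H](O[Si](C)(C)C(C)(C)C)C(=C)C(O[Si](C)(C)C)c1c(OCOC)ccc(OCOC)c1C(O[Si](C)(C)C)C=C
F2 | step 11 | 2-[(1R)-1-(tert-butyldimethylsilyloxy)-4-methylpent-3-en-1-yl]-5,8-bis(methoxymethoxy)-1,4-bis(trimethylsilyloxy)-1,4-dihydronaphthalene | CC(C)=CC[C@@H](O[Si](C)(C)C(C)(C)C)C1=CC(O[Si](C)(C)C)c2c(OCOC)ccc(OCOC)c2C1O[Si](C)(C)C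
F3 | step 10 | 3-[(3R)-3-(tert-butyldimethylsilyloxy)-6-methylhepta-1,5-dien-2-yl]-4,7-bis(methoxymethoxy)-1,3-dihydro-2-benzofuran-1-ol | CC(C)=CC[C@@H](O[Si](C)(C)C(C)(C)C)C(=C)C1OC(O)c2c(OCOC)ccc(OCOC)c12
F4 | step 6 | tributyl[(3R)-3-(tert-butyldimethylsilyloxy)-6-methylhepta-1,5-dien-2-yl]stannane | CC(C)=CC[C@@H](O[Si](C)(C)C(C)(C)C)C(=C)[Sn](CCCC)(CCCC)CCCC
F5 | step 6 | (3R)-3-(tert-butyldimethylsilyloxy)-2-iodo-6-methylhepta-1,5-diene | CC(C)=CC[C@@H](O[Si](C)(C)C(C)(C)C)C(I)=C
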